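The numbers come from no measurement; the run is a simulation.

The constants of this flask set two channels against each other, an enzyme step inhibited by the square of [substrate] and a dimerisation that grows with that square, so I looked for the concentration at which both draw equally on the substrate.

substrate 10 mM; enzyme 0.01 mol%; time 15 min

    substrate + enzyme → target + enzyme, rate k1*[substrate]*[enzyme]/(1 + ([substrate]/Km1) + ([substrate]/Ksi1)^2) (Km1 = 5.4 mM, Ksi1 = 1.8 mM, k1 = 2.1 × 10⁶ /M/s)
    target + enzyme ⇌ isomer of the product + enzyme, rate k2*[enzyme]*[target] forward; the back reaction follows from the equilibrium constant (K2 = 3.9, k2 = 2.0 × 10⁵ /M/s)
    2 substrate → homo dimer (k3 = 22 /M/s)

- in percentages every species weighs as the substrate in it: one homo dimer counts as two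
- for a step with 2 of a species take k times the square, and two of it per event
- run time (flask): 15 min

* how much target there is at 15 min, in percent of the substrate charged
* how much isomer of the product there is at 15 min, in percent of the substrate charged

I built the flask up by hand. I began with the first step by itself: the loading gave [enzyme] = 0.00100 mM and so k1[enzyme] = 2.10 /s, held back at the charge by a denominator of 33.7. Integrating the rate law brought substrate to a hundredth of its charge in 10.4 s, far less than the run of 15 min, so the answer was a matter of shares, not of speed.

Adding the second step changed the split of the enzyme's product: target and isomer of the product relaxed with a half-life of 2.76 s, much shorter than the run, so I took 20.4% of the pair as target.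

The third step cost yield. At the charge the enzyme used substrate at 0.142 of the rate of dimerisation, but that ratio climbs as [substrate] falls. Keeping the squared term of the denominator and dropping the rest, I set that ratio equal to one and got the crossover concentration: the cube root of k1[enzyme] times Ksi squared, over twice the dimerisation constant. In powers of ten, its cube against the cube of the charge had the logarithm −0.811, its own logarithm against the charge was −0.270, and it stood at 5.37 mM. With a crude cut there, counting substrate above it as going to homo dimer and substrate below it as going through the enzyme, I put 53.7% through the enzyme, which gave an estimate of 11.0% of target and 42.7% of isomer of the product.

The forecast gave 11% of target and 42.8% of isomer of the product, noting that “Substrate inhibition favours dimerisation early on”.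

The simulation of the flask gave 11.0% of target and 42.9% of isomer of the product, together 53.9% against the crossover's 53.7%. In the neighbour flask with 0.004 mol% of enzyme, the logarithm of the crossover fell by 0.133, which put the crossover at 3.95 mM, a share of 39.5%; that neighbour flask read 8.22% of target and 32.1% of isomer of the product. The flask with 0.01 mol% of enzyme had come to rest, with 0% of its substrate left and a half-life of its slowest mode of 2.76 s at 15.0 min. At 150 min it still read 11.0% of target and 42.9% of isomer of the product.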